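**Retrosynthetic overview**

1. Late disconnections: the C3 aroyl group (vinylic lithiation/acylation), the C1 prenyl group (bridgehead alkylation), and the C7 prenyl/H pair (allylation of a C7 nitronate, then radical removal of the nitro group, which serves as a traceless activator).
2. Ring B (C5–C6–C7–C8–C1–C9) is closed at C6–C7 by a Michael-initiated ring closure: 2-methyl-1-nitropropene adds to C1 of a monocyclic ring A trione (C1–C8, bringing in C8 with its two methyls and C7), and the nitronate carbon C7 then displaces iodide from C6.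
3. Enabling feature: in ring A (C1–C2–C3–C4–C5–C9) the prochiral quaternary C5 carries the iodomethyl carbon C6 and the lavandulyl arm, and lies 1,3 across the C9 carbonyl from the nucleophilic, epimerisable methylene C1. A two-carbon nitroalkene can therefore bridge C1 and C6, and the quaternary C5 keeps ring A from aromatising.
4. Ring A is assembled from dimethyl malonate (C4–C5–C9), (R)-lavandulyl iodide, CH2I2 and the methyl acetoacetate dianion (C1–C2–C3) by Claisen/Dieckmann/decarboxylation.
5. Order of ring formation: ring A (step 4), then ring B (step 5).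

Key step: step 5

Remark: (R)-(−)-lavandulol is taken as a purchasable enantiopure building block; "Lav" means its (2S)-5-methyl-2-(prop-1-en-2-yl)hex-4-en-1-yl group, and all intermediates use the target's core numbering (C1 prenyl bridgehead, C5 Lav bridgehead, C9 bridging carbonyl).

**Route**

Step 1
Reactants: 1 (R)-lavandulol
Product: 2 (R)-lavandulyl iodide [(5R)-5-(iodomethyl)-2,6-dimethylhepta-2,6-diene]
Conditions: I2, PPh3, imidazole, CH2Cl2, 0 → 25 °C
Reagents that add atoms: iodine, II
Why: Appel-type iodination of the primary alcohol proceeds by SN2 at CH2 and leaves the neighbouring stereocentre untouched.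

Step 2
Reactants: 2 (R)-lavandulyl iodide; 3 dimethyl malonate
Product: 4 dimethyl 2-Lav-malonate
Conditions: 3 (3 equiv), NaH, THF–DMF, 0 → 60 °C
Reagents that add atoms: none
Why: Malonic ester alkylation (SN2 of the sodium enolate on the primary iodide, excess malonate against double alkylation) carries the lavandulyl stereocentre over unchanged; its descriptor becomes S only through the priority rules.

Step 3
Reactants: 4 dimethyl 2-Lav-malonate
Product: 5 dimethyl 2-(iodomethyl)-2-Lav-malonate
Conditions: NaH, THF, 25 °C; CH2I2 (5 equiv), 65 °C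
Reagents that add atoms: diiodomethane, ICI
Why: SN2 iodomethylation of the tertiary malonate enolate installs C6 as a neopentyl iodide, which should resist a second displacement and so survive as the latent electrophile.

Step 4
Reactants: 5 dimethyl 2-(iodomethyl)-2-Lav-malonate; 6 methyl acetoacetate
Product: 9 2-(iodomethyl)-2-Lav-cyclohexane-1,3,5-trione (enolised), via dioxo ester 7 (not isolated), via cyclic keto ester 8 (not isolated)
Conditions: 6 (2.5 equiv), NaH, n-BuLi, THF, 0 → 25 °C; NaOH, H2O–MeOH, 60 °C; then HCl to pH 3, 40 °C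
Reagents that add atoms: none
Why: Crossed Claisen acylation of the acetoacetate dianion at its γ-carbon by one malonate ester, Dieckmann closure onto the second ester and saponification–decarboxylation should give ring A, whose quaternary C5 blocks aromatisation and leaves two diastereotopic ring methylenes.

Step 5
Reactants: 9 2-(iodomethyl)-2-Lav-cyclohexane-1,3,5-trione; 10 2-methyl-1-nitroprop-1-ene
Product: 12 (1S,5R,7S)-8,8-dimethyl-5-Lav-7-nitrobicyclo[3.3.1]nonane-2,4,9-trione, via Michael adduct 11 (not isolated)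
Conditions: N-(9-anthracenylmethyl)-O-allylcinchonidinium or -cinchoninium bromide (10 mol%, the pseudoenantiomer that delivers the drawn configuration), Cs2CO3 (2.5 equiv), toluene, 0 → 45 °C; aqueous citric acid work-up
Reagents that add atoms: none
Why: Proposed new method: the enolate of 9, ion-paired with the chiral ammonium, should add through a ring methylene (C1) to nitroalkene 10 (C1–C8); in adduct 11 the hindered 2-tert-alkyl-1,3-dione unit stays in the C1–H keto form, and the nitronate carbon C7 then displaces iodide from the neopentyl C6 in a 6-exo-tet SN2 closure of ring B. The closest known reactions are Michael/alkylation and Michael/Henry dominos of 1,3-dicarbonyls with nitroalkenes under organocatalysis or phase transfer (nitrocyclopropanes, bridged bicycles) and intramolecular enolate alkylations by neopentyl iodides. C-alkylation is secured because O-alkylation of the nitronate would need an eight-membered ring, and the ring can only close when the C1 arm and the CH2I group are cis-diaxial, which the epimerisable C1–H centre allows. The configuration of C1 is tied to C5 by the bridge, and C5 becomes stereogenic through the choice between the two diastereotopic methylenes of 9. Because the hindered Michael addition should be reversible, the chiral cation is expected to select the ring-closing transition state (dynamic kinetic desymmetrisation); the cinchonidinium salt or its pseudoenantiomeric cinchoninium salt would be matched to the (1S,5R) core in a screen. C7 is left as the equilibrating exo (equatorial) nitro epimer and is fixed later.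

Step 6
Reactants: 12 (1S,5R,7S)-8,8-dimethyl-5-Lav-7-nitrobicyclo[3.3.1]nonane-2,4,9-trione
Product: 13 (1S,5R,7S)-2-methoxy-8,8-dimethyl-5-Lav-7-nitrobicyclo[3.3.1]non-2-ene-4,9-dione
Conditions: HC(OMe)3, MeOH, camphorsulfonic acid (cat.), 25 °C
Reagents that add atoms: trimethyl orthoformate, COC(OC)OC
Why: Acid-catalysed enol ether formation masks the acidic C2/C4 β-diketone; under equilibrating conditions the methoxy group should settle on C2, remote from the quaternary C5 and its Lav arm (the C4 regioisomer can be hydrolysed back to 12).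

Step 7
Reactants: 13 (1S,5R,7S)-2-methoxy-8,8-dimethyl-5-Lav-7-nitrobicyclo[3.3.1]non-2-ene-4,9-dione
Product: 14 (1S,5R,7R)-2-methoxy-8,8-dimethyl-7-(3-methylbut-2-en-1-yl)-5-Lav-7-nitrobicyclo[3.3.1]non-2-ene-4,9-dione (prenyl exo, nitro endo)
Conditions: prenyl acetate, Pd(PPh3)4 (5 mol%), DBU, THF, 50 °C
Reagents that add atoms: prenyl acetate (3-methylbut-2-en-1-yl acetate), CC(=O)OCC=C(C)C
Why: Tsuji–Trost allylation of the C7 nitronate at the unsubstituted terminus of the π-prenyl complex gives the tertiary nitro compound; the electrophile should enter from the open exo face, but this configuration is erased in step 8.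

Step 8
Reactants: 14 (1S,5R,7R)-2-methoxy-8,8-dimethyl-7-(3-methylbut-2-en-1-yl)-5-Lav-7-nitrobicyclo[3.3.1]non-2-ene-4,9-dione
Product: 15 (1S,5R,7R)-2-methoxy-8,8-dimethyl-7-(3-methylbut-2-en-1-yl)-5-Lav-bicyclo[3.3.1]non-2-ene-4,9-dione (7-prenyl endo)
Conditions: Bu3SnH (5 equiv), AIBN (0.3 equiv), toluene, 110 °C
Reagents that add atoms: none
Why: Radical denitration of the tertiary nitro group gives a planar C7 radical that should take hydrogen from tributyltin hydride on the open exo face (the endo face lies over ring A), so that H ends exo and the prenyl group endo as in the target; C1 still bears H, so no prenyl group sits in 5-exo reach of the radical.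

Step 9
Reactants: 15 (1S,5R,7R)-2-methoxy-8,8-dimethyl-7-(3-methylbut-2-en-1-yl)-5-Lav-bicyclo[3.3.1]non-2-ene-4,9-dione
Product: 16 (1S,5R,7R)-2-methoxy-8,8-dimethyl-1,7-bis(3-methylbut-2-en-1-yl)-5-Lav-bicyclo[3.3.1]non-2-ene-4,9-dione
Conditions: LDA (LiN(i-Pr)2), THF, −78 °C; prenyl bromide, −78 → 0 °C
Reagents that add atoms: prenyl bromide (1-bromo-3-methylbut-2-ene), CC(C)=CCBr
Why: Bridgehead lithiation at C1, the only sp3 C–H next to a ketone (C9), followed by SN2 alkylation with the reactive allylic bromide makes the C1 quaternary centre with retention, the exo position being the only one open at a bridgehead.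

Step 10
Reactants: 16 (1S,5R,7R)-2-methoxy-8,8-dimethyl-1,7-bis(3-methylbut-2-en-1-yl)-5-Lav-bicyclo[3.3.1]non-2-ene-4,9-dione; 17 3-acetoxybenzoyl chloride
Product: 18 3-{[(1S,5S,7R)-2-methoxy-8,8-dimethyl-1,7-bis(3-methylbut-2-en-1-yl)-5-Lav-4,9-dioxobicyclo[3.3.1]non-2-en-3-yl]carbonyl}phenyl acetate
Conditions: LiTMP (lithium 2,2,6,6-tetramethylpiperidide), THF, −78 °C; then 17, −78 °C
Reagents that add atoms: none
Why: Vinylic lithiation at C3 of the vinylogous ester with the hindered amide base and C-acylation by the acid chloride introduces the aroyl group; no bridgehead proton remains to compete.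

Step 11
Reactants: 18 3-{[(1S,5S,7R)-2-methoxy-8,8-dimethyl-1,7-bis(3-methylbut-2-en-1-yl)-5-Lav-4,9-dioxobicyclo[3.3.1]non-2-en-3-yl]carbonyl}phenyl acetate
Product: 19 CNP0103487.1, (1R,5R,7R)-4-hydroxy-3-(3-hydroxybenzoyl)-8,8-dimethyl-1,7-bis(3-methylbut-2-en-1-yl)-5-Lav-bicyclo[3.3.1]non-3-ene-2,9-dione
Conditions: LiOH, dioxane–H2O, 90 °C; then aqueous HCl
Reagents that add atoms: lithium hydroxide, [Li+].[OH-]
Why: Hydroxide addition–elimination at C2 cleaves the vinylogous methyl ester and saponifies the aryl acetate in one operation, touching no stereocentre.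

**Compound list**

1 | (R)-lavandulol, (2R)-5-methyl-2-(prop-1-en-2-yl)hex-4-en-1-ol | C=C(C)[C@@H](CC=C(C)C)CO | starting material
2 | (R)-lavandulyl iodide, (5R)-5-(iodomethyl)-2,6-dimethylhepta-2,6-diene | C=C(C)[C@@H](CC=C(C)C)CI | intermediate
3 | dimethyl malonate | COC(=O)CC(=O)OC | starting material
4 | dimethyl 2-[(2S)-5-methyl-2-(prop-1-en-2-yl)hex-4-en-1-yl]malonate | C=C(C)[C@@H](CC=C(C)C)CC(C(=O)OC)C(=O)OC | intermediate
5 | dimethyl 2-(iodomethyl)-2-[(2S)-5-methyl-2-(prop-1-en-2-yl)hex-4-en-1-yl]malonate | C=C(C)[C@@H](CC=C(C)C)CC(CI)(C(=O)OC)C(=O)OC | intermediate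
6 | methyl acetoacetate (methyl 3-oxobutanoate) | COC(=O)CC(C)=O | starting material
7 | dimethyl 2-(iodomethyl)-2-Lav-3,5-dioxoheptanedioate (both configurations at the new quaternary carbon) | C=C(C)[C@@H](CC=C(C)C)CC(CI)(C(=O)OC)C(=O)CC(=O)CC(=O)OC | intermediate
8 | methyl 3-(iodomethyl)-3-Lav-2,4,6-trioxocyclohexane-1-carboxylate (ring stereocentres unassigned, lost on decarboxylation) | C=C(C)[C@@H](CC=C(C)C)CC1(CI)C(=O)CC(=O)C(C(=O)OC)C1=O | intermediate
9 | 2-(iodomethyl)-2-[(2S)-5-methyl-2-(prop-1-en-2-yl)hex-4-en-1-yl]cyclohexane-1,3,5-trione (triketo form shown; C5 prochiral) | C=C(C)[C@@H](CC=C(C)C)CC1(CI)C(=O)CC(=O)CC1=O | intermediate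
10 | 2-methyl-1-nitroprop-1-ene | CC(C)=C[N+](=O)[O-] | starting material
11 | 2-(iodomethyl)-2-Lav-6-(2-methyl-1-nitropropan-2-yl)cyclohexane-1,3,5-trione, quaternary carbon (core C5) configured as in 12, nitroalkyl-bearing carbon (core C1) epimerisable | C=C(C)[C@@H](CC=C(C)C)C[C@@]1(CI)C(=O)CC(=O)C(C(C)(C)C[N+](=O)[O-])C1=O | intermediate
12 | (1S,5R,7S)-8,8-dimethyl-5-Lav-7-nitrobicyclo[3.3.1]nonane-2,4,9-trione (exo-nitro epimer shown, C7 labile) | C=C(C)[C@@H](CC=C(C)C)C[C@@]12C[C@H]([N+](=O)[O-])C(C)(C)[C@@H](C(=O)CC1=O)C2=O | intermediate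
13 | (1S,5R,7S)-2-methoxy-8,8-dimethyl-5-Lav-7-nitrobicyclo[3.3.1]non-2-ene-4,9-dione | C=C(C)[C@@H](CC=C(C)C)C[C@@]12C[C@H]([N+](=O)[O-])C(C)(C)[C@@H](C(OC)=CC1=O)C2=O | intermediate
14 | (1S,5R,7R)-2-methoxy-8,8-dimethyl-7-(3-methylbut-2-en-1-yl)-5-Lav-7-nitrobicyclo[3.3.1]non-2-ene-4,9-dione (prenyl exo, nitro endo) | C=C(C)[C@@H](CC=C(C)C)C[C@@]12C[C@@](CC=C(C)C)([N+](=O)[O-])C(C)(C)[C@@H](C(OC)=CC1=O)C2=O | intermediate
15 | (1S,5R,7R)-2-methoxy-8,8-dimethyl-7-(3-methylbut-2-en-1-yl)-5-Lav-bicyclo[3.3.1]non-2-ene-4,9-dione (7-prenyl endo) | C=C(C)[C@@H](CC=C(C)C)C[C@@]12C[C@@H](CC=C(C)C)C(C)(C)[C@@H](C(OC)=CC1=O)C2=O | intermediate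
16 | (1S,5R,7R)-2-methoxy-8,8-dimethyl-1,7-bis(3-methylbut-2-en-1-yl)-5-Lav-bicyclo[3.3.1]non-2-ene-4,9-dione | C=C(C)[C@@H](CC=C(C)C)C[C@@]12C[C@@H](CC=C(C)C)C(C)(C)[C@@](CC=C(C)C)(C(OC)=CC1=O)C2=O | intermediate
17 | 3-acetoxybenzoyl chloride | CC(=O)Oc1cccc(C(=O)Cl)c1 | starting material
18 | 3-{[(1S,5S,7R)-2-methoxy-8,8-dimethyl-1,7-bis(3-methylbut-2-en-1-yl)-5-Lav-4,9-dioxobicyclo[3.3.1]non-2-en-3-yl]carbonyl}phenyl acetate | C=C(C)[C@@H](CC=C(C)C)C[C@@]12C[C@@H](CC=C(C)C)C(C)(C)[C@@](CC=C(C)C)(C(OC)=C(C(=O)c3cccc(OC(C)=O)c3)C1=O)C2=O | intermediate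
19 | CNP0103487.1, (1R,5R,7R)-4-hydroxy-3-(3-hydroxybenzoyl)-8,8-dimethyl-1,7-bis(3-methylbut-2-en-1-yl)-5-[(2S)-5-methyl-2-(prop-1-en-2-yl)hex-4-en-1-yl]bicyclo[3.3.1]non-3-ene-2,9-dione | C=C(C)[C@@H](CC=C(C)C)C[C@@]12C[C@@H](CC=C(C)C)C(C)(C)[C@@](CC=C(C)C)(C(=O)C(C(=O)c3cccc(O)c3)=C1O)C2=O | target

**Summary**

Total step count: 11. Longest linear sequence: 11 steps (1 → 19).

Steps most likely to fail:

Step 5 (carries the label). What may go wrong: C-alkylation of the weakly nucleophilic nitronate at the neopentyl iodide is too slow, so the reversible Michael addition runs backwards and control over which ring methylene is bridged is lost. Fallback, from 4 back to 12, with known reactions only: C6 is carried as a formyl group and ring B is closed by a nitro-aldol instead of an alkylation. Malonate 4 is dimethoxymethylated (TiCl4, Et3N, HC(OMe)3, CH2Cl2) to the acetal malonate F1. The conditions of step 4 then lead through the acetal dioxo ester F2 and the acetal cyclic keto ester F3 to the acetal trione F4, and aqueous formic acid unmasks the 2-formyl trione F5. With 10 and a bifunctional cinchona squaramide (CH2Cl2, 0 °C), the Michael adduct F6 closes by an intramolecular Henry reaction, again at C6–C7, to the 6-hydroxy-7-nitro bicycle F7. Dehydration on basic Al2O3 gives the 6-ene nitroalkene F8, and transfer hydrogenation with a Hantzsch ester and a thiourea catalyst returns 12.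

Step 7. What may go wrong: the bulky π-prenyl palladium complex does not reach the nitronate carbon flanked by the quaternary C8, leaving O-allylation or no conversion. Fallback, from 13 back to 14: allylation with the smaller allyl acetate under the same Tsuji–Trost conditions gives the 7-allyl-7-nitro compound F9. Cross metathesis of its terminal alkene with 2-methylbut-2-ene and RuCl2(=CHPh)(PCy3)(H2IMes) (second-generation Grubbs catalyst, CH2Cl2, 40 °C) then gives 14. The trisubstituted and 1,1-disubstituted alkenes of the other side chains should not take part.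

Step 9. What may go wrong: the bridgehead carbanion next to the gem-dimethyl carbon is alkylated too slowly by prenyl bromide, so proton return or metalation at C3 takes over. Fallback, from 15 back to 16: the bridgehead lithium species is quenched with I2 to the 1-iodo compound F10. Radical allylation with allyltributylstannane and AIBN (Keck allylation, benzene, 80 °C) gives the 1-allyl compound F11. Cross metathesis with 2-methylbut-2-ene and RuCl2(=CHPh)(PCy3)(H2IMes) then gives 16.

Further compounds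
F1 | step 5 | dimethyl 2-(dimethoxymethyl)-2-Lav-malonate | C=C(C)[C@@H](CC=C(C)C)CC(C(OC)OC)(C(=O)OC)C(=O)OC
F2 | step 5 | dimethyl 2-(dimethoxymethyl)-2-Lav-3,5-dioxoheptanedioate (not isolated) | C=C(C)[C@@H](CC=C(C)C)CC(C(OC)OC)(C(=O)OC)C(=O)CC(=O)CC(=O)OC
F3 | step 5 | methyl 3-(dimethoxymethyl)-3-Lav-2,4,6-trioxocyclohexane-1-carboxylate (not isolated) | C=C(C)[C@@H](CC=C(C)C)CC1(C(OC)OC)C(=O)CC(=O)C(C(=O)OC)C1=O
F4 | step 5 | 2-(dimethoxymethyl)-2-Lav-cyclohexane-1,3,5-trione | C=C(C)[C@@H](CC=C(C)C)CC1(C(OC)OC)C(=O)CC(=O)CC1=O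
F5 | step 5 | 2-formyl-2-Lav-cyclohexane-1,3,5-trione (1,3,5-trioxo-2-Lav-cyclohexane-2-carbaldehyde) | C=C(C)[C@@H](CC=C(C)C)CC1(C=O)C(=O)CC(=O)CC1=O
F6 | step 5 | 2-formyl-2-Lav-6-(2-methyl-1-nitropropan-2-yl)cyclohexane-1,3,5-trione (not isolated; nitroalkyl-bearing carbon epimerisable) | C=C(C)[C@@H](CC=C(C)C)C[C@@]1(C=O)C(=O)CC(=O)C(C(C)(C)C[N+](=O)[O-])C1=O
F7 | step 5 | (1S,5R)-6-hydroxy-8,8-dimethyl-5-Lav-7-nitrobicyclo[3.3.1]nonane-2,4,9-trione (C6/C7 epimers) | C=C(C)[C@@H](CC=C(C)C)C[C@@]12C(O)C([N+](=O)[O-])C(C)(C)[C@@H](C(=O)CC1=O)C2=O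
F8 | step 5 | (1S,5R)-8,8-dimethyl-5-Lav-7-nitrobicyclo[3.3.1]non-6-ene-2,4,9-trione | C=C(C)[C@@H](CC=C(C)C)C[C@@]12C=C([N+](=O)[O-])C(C)(C)[C@@H](C(=O)CC1=O)C2=O
F9 | step 7 | (1S,5R,7R)-2-methoxy-8,8-dimethyl-5-Lav-7-nitro-7-(prop-2-en-1-yl)bicyclo[3.3.1]non-2-ene-4,9-dione | C=C(C)[C@@H](CC=C(C)C)C[C@@]12C[C@@](CC=C)([N+](=O)[O-])C(C)(C)[C@@H](C(OC)=CC1=O)C2=O
F10 | step 9 | (1R,5R,7R)-1-iodo-2-methoxy-8,8-dimethyl-7-(3-methylbut-2-en-1-yl)-5-Lav-bicyclo[3.3.1]non-2-ene-4,9-dione | C=C(C)[C@@H](CC=C(C)C)C[C@@]12C[C@@H](CC=C(C)C)C(C)(C)[C@@](I)(C(OC)=CC1=O)C2=O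
F11 | step 9 | (1S,5R,7R)-2-methoxy-8,8-dimethyl-7-(3-methylbut-2-en-1-yl)-5-Lav-1-(prop-2-en-1-yl)bicyclo[3.3.1]non-2-ene-4,9-dione | C=C(C)[C@@H](CC=C(C)C)C[C@@]12C[C@@H](CC=C(C)C)C(C)(C)[C@@](CC=C)(C(OC)=CC1=O)C2=O
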